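**Strategy.** The lone stereocentre (C2 of the tetradecyl chain) lies between two methylenes, benzylic C1 and C3, so reduction or hydration chemistry cannot tell its flanks apart. The route instead inserts C1–C2 as a vinyl group on boron. A Pd/Mandyphos-catalysed enantioselective conjunctive cross-coupling joins the ate complex of vinylB(pin) and dodecylmagnesium bromide with 3,5-bis(benzyloxy)phenyl triflate. One metal-induced 1,2-metallate shift forms the aryl–C1 and C2–C3 bonds and sets C2 as a C–B bond, oxidised in the same flask with retention. Three achiral fragments are thus the precursor; debenzylation and chemoselective phenol mono-acetylation of the resorcinol ring finish the synthesis.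

Key step: step 2

Assumption: 3,5-bis(benzyloxy)phenol 1, vinylboronic acid pinacol ester 3 and dodecylmagnesium bromide 4 (ethereal solution) are taken as commercial.

Assumption: the (Sp,Sp)-Mandyphos antipode is taken to give the (S)-boronate when the migrating group is a primary alkyl; the equally available (Rp,Rp)-antipode would replace it, with no other change, if a trial run showed the opposite sense.

The target is the (S)-enantiomer: at C2 the priorities are OH > CH2Ar > dodecyl > H.

Step 1
Reactants: 1 3,5-bis(benzyloxy)phenol
Product: 2 3,5-bis(benzyloxy)phenyl trifluoromethanesulfonate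
Conditions: Tf2O, pyridine, CH2Cl2, 0 °C
Reagents that add atoms: trifluoromethanesulfonic anhydride, O=S(=O)(OS(=O)(=O)C(F)(F)F)C(F)(F)F
Why: O-sulfonylation of a phenol by triflic anhydride with pyridine as base is fast and clean, the benzyl ethers are inert, and no stereocentre is involved.

Step 2
Reactants: 2 3,5-bis(benzyloxy)phenyl trifluoromethanesulfonate; 3 vinylboronic acid pinacol ester; 4 dodecylmagnesium bromide
Product: 7 (2S)-1-[3,5-bis(benzyloxy)phenyl]tetradecan-2-ol, via bromomagnesium dodecyl(vinyl)pinacolatoborate 5 (not isolated), via (S)-secondary alkyl pinacol boronate 6 (not isolated)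
Conditions: 4, 3, NaOTf, THF, 0 °C → rt; then Pd(OAc)2 (2 mol%), (Sp,Sp)-Mandyphos (2.4 mol%), 2, THF, 60 °C; then 3 M aq NaOH, 30% H2O2, 0 °C → rt
Reagents that add atoms: vinylboronic acid pinacol ester 3, C=CB1OC(C)(C)C(C)(C)O1; dodecylmagnesium bromide 4, CCCCCCCCCCCC[Mg]Br; hydrogen peroxide, OO
Why: Oxidative addition of Pd(0)/Mandyphos to the C–OTf bond of 2 gives a cationic arylpalladium(II) that binds the vinyl π-bond of four-coordinate borate 5; this triggers an anti 1,2-shift of the dodecyl group from boron to the α-carbon while palladium bonds to the terminal carbon, and C(sp3)–C(sp2) reductive elimination from the β-boryl alkylpalladium aryl releases 6 with the aryl–C1 and C2–C3 bonds formed. The reaction type is the known catalytic enantioselective conjunctive cross-coupling (metal-induced 1,2-metallate rearrangement) of Grignard-derived vinylboron ate complexes with aryl triflates, in which primary alkyl migrating groups and alkoxy-substituted aryl triflates are ordinary partners. No ring is closed. The single new stereocentre C2 is controlled by the C2-symmetric Mandyphos ligand, which selects the alkene face bound by palladium in the migration step; the (Sp,Sp) ligand is expected to give (S)-6, and the stereoretentive boron-to-oxygen shift with NaOH/H2O2 then gives (S)-7. The step needs chemoselectivity for the metallate shift over direct Suzuki-type transfer of vinyl or dodecyl and over β-hydride elimination: the non-coordinating triflate, with NaOTf driving ate formation and sequestering bromide, keeps palladium cationic and free to bind the alkene, the tetracoordinate borate offers no B–O–Pd transmetallation path, and the wide-bite bisphosphine makes reductive elimination fast. The benzyl ethers are inert throughout.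

Step 3
Reactants: 7 (2S)-1-[3,5-bis(benzyloxy)phenyl]tetradecan-2-ol
Product: 8 5-[(2S)-2-hydroxytetradecyl]benzene-1,3-diol
Conditions: H2 (1 atm), 10% Pd/C, EtOAc/EtOH, rt
Reagents that add atoms: none
Why: Catalytic hydrogenolysis cleaves both benzylic aryl ether C–O bonds, while the homobenzylic C2–OH bond is not benzylic and should stay, so the stereocentre is untouched.

Step 4
Reactants: 8 5-[(2S)-2-hydroxytetradecyl]benzene-1,3-diol
Product: 9 3-hydroxy-5-[(2S)-2-hydroxytetradecyl]phenyl acetate
Conditions: Ac2O (1.0 equiv), 1 M aq NaOH (1.0 equiv), THF/H2O, 0 °C; then pH 6 buffer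
Reagents that add atoms: acetic anhydride, CC(=O)OC(C)=O
Why: In this Schotten–Baumann-type O-acetylation the mono-phenoxide is far more nucleophilic toward acetic anhydride than the neutral secondary alcohol; the two phenols are equivalent by rotation about the aryl–C1 bond, so only one mono-acetate can form, and the liberated acetic acid consumes the base and stops hydrolysis, leaving the stereocentre untouched.

**Compound list**
1 | 3,5-bis(benzyloxy)phenol | Oc1cc(OCc2ccccc2)cc(OCc2ccccc2)c1 | starting material
2 | 3,5-bis(benzyloxy)phenyl trifluoromethanesulfonate | O=S(=O)(Oc1cc(OCc2ccccc2)cc(OCc2ccccc2)c1)C(F)(F)F | intermediate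
3 | vinylboronic acid pinacol ester (4,4,5,5-tetramethyl-2-vinyl-1,3,2-dioxaborolane) | C=CB1OC(C)(C)C(C)(C)O1 | starting material
4 | dodecylmagnesium bromide | CCCCCCCCCCCC[Mg]Br | starting material
5 | bromomagnesium dodecyl(vinyl)pinacolatoborate (ate complex) | CCCCCCCCCCCC[B-]1(C=C)OC(C)(C)C(C)(C)O1.[Mg+]Br | intermediate
6 | 2-[(2S)-1-[3,5-bis(benzyloxy)phenyl]tetradecan-2-yl]-4,4,5,5-tetramethyl-1,3,2-dioxaborolane | CCCCCCCCCCCC[C@H](B1OC(C)(C)C(C)(C)O1)Cc1cc(OCc2ccccc2)cc(OCc2ccccc2)c1 | intermediate
7 | (2S)-1-[3,5-bis(benzyloxy)phenyl]tetradecan-2-ol | CCCCCCCCCCCC[C@H](O)Cc1cc(OCc2ccccc2)cc(OCc2ccccc2)c1 | intermediate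
8 | 5-[(2S)-2-hydroxytetradecyl]benzene-1,3-diol | CCCCCCCCCCCC[C@H](O)Cc1cc(O)cc(O)c1 | intermediate
9 | 3-hydroxy-5-[(2S)-2-hydroxytetradecyl]phenyl acetate (CNP0339839.1) | CCCCCCCCCCCC[C@H](O)Cc1cc(O)cc(OC(C)=O)c1 | target

**Total step count:** 4
**Longest linear sequence:** 4 steps (1 → 2 → 7 → 8 → 9)

**Steps most likely to fail**

Step 2. The arylpalladium may take vinyl or dodecyl directly from boron without the metallate shift, the alkylpalladium intermediate may undergo β-hydride elimination, ate-complex formation may be incomplete, or facial selectivity may be insufficient. The fallback separates C–C bond formation from asymmetric induction and sets out from 2. Suzuki–Miyaura coupling of 2 (Pd(dppf)Cl2, K3PO4, dioxane/H2O, 80 °C) with (E)-tetradec-1-en-1-ylboronic acid pinacol ester F1 should give (E)-1-[3,5-bis(benzyloxy)phenyl]tetradec-1-ene F2; F1 is made beforehand by Cp2Zr(H)Cl-catalysed hydroboration of commercial tetradec-1-yne with pinacolborane. Shi epoxidation of this trans-disubstituted styrene with the L-fructose-derived ketone catalyst (Oxone, K2CO3 buffer, MeCN/dimethoxymethane/H2O, 0 °C) should give (2S,3S)-2-[3,5-bis(benzyloxy)phenyl]-3-dodecyloxirane F3. Hydrogenation over Pd/C (H2, EtOAc/EtOH) should then cleave the benzylic epoxide C–O bond and both benzyl ethers while the C–O bond at the dodecyl-bearing carbon keeps its configuration, so the fallback rejoins the route at 8.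

Step 4. The acetylation may run on to the bis-phenol acetate or stop short, so that the mono-acetate is obtained only as part of a statistical mixture, and prolonged exposure to base may hydrolyse or scramble the aryl ester. The fallback replaces the statistical acylation by an enzyme-controlled deacylation and sets out from 8. Exhaustive phenol acetylation (Ac2O, 2.5 equiv, aq NaOH, THF, 0 °C) should give 5-[(2S)-2-hydroxytetradecyl]-1,3-phenylene diacetate F4. Lipase-catalysed alcoholysis of F4 (immobilised Candida antarctica lipase B, n-butanol, MTBE, rt) should remove one aryl acetate and slow markedly at the more polar mono-acetate, as is typical of lipase deacylation of diacetates of dihydric phenols. The hindered secondary alcohol is a poor acyl acceptor, and the fallback rejoins the route at 9.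

Step 3. Debenzylation may stall through poisoning of the palladium surface by traces of ferrocenyl phosphine carried over from step 2, or through poor solubility of the lipophilic substrate. The fallback replaces surface-catalysed reduction by Lewis-acid dealkylation, sets out from 7 and makes no new compound (F0). BCl3 with pentamethylbenzene as cation scavenger (CH2Cl2, −78 °C, methanol quench) should cleave both aryl benzyl ethers; the secondary alcohol is held as a borate and is released on quench, so the fallback rejoins the route at 8.

**Further compounds**
F1 | step 2 | (E)-tetradec-1-en-1-ylboronic acid pinacol ester | CCCCCCCCCCCC/C=C/B1OC(C)(C)C(C)(C)O1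
F2 | step 2 | (E)-1-[3,5-bis(benzyloxy)phenyl]tetradec-1-ene | CCCCCCCCCCCC/C=C/c1cc(OCc2ccccc2)cc(OCc2ccccc2)c1
F3 | step 2 | (2S,3S)-2-[3,5-bis(benzyloxy)phenyl]-3-dodecyloxirane | CCCCCCCCCCCC[C@@H]1O[C@H]1c1cc(OCc2ccccc2)cc(OCc2ccccc2)c1
F4 | step 4 | 5-[(2S)-2-hydroxytetradecyl]-1,3-phenylene diacetate | CCCCCCCCCCCC[C@H](O)Cc1cc(OC(C)=O)cc(OC(C)=O)c1
F0 | step 3 | none | none
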